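**Plan**

- Retrosynthesis: the acetyl–O bond and the four benzyl groups come off first. The C2'–C3' bond is then cut to a Weinreb amide and an eleven-carbon terminal alkyne. Finally the C6–C1' and C1–carboxyl bonds are cut together, back to a 3,5-dioxygenated benzyne and a malonate.
- Enabling feature: the carboxyl carbon sits on ring atom C1 and the benzylic CH2 (C1') on the neighbouring ring atom C6. Only C1 has an oxygen-bearing neighbour (C2); C6 is flanked by C5–H, and the second oxygen is at C4. This is the pattern an unsymmetrical 3,5-dialkoxybenzyne gives with a malonate.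
- Forward order: 3,5-bis(benzyloxy)phenol → ortho-silyl aryl triflate → aryne/malonate insertion to the homophthalate (no ring is built; the benzene ring is present from the start) → Weinreb amide at the aliphatic ester → ynone → carbinol → acetate → one hydrogenation that saturates the chain and removes all benzyl groups.
- Stereochemistry: the single stereocentre (C2', R in the target) is set by Noyori transfer hydrogenation of the ynone with the (S,S)-TsDPEN ruthenium catalyst. It is S at the propargylic stage and becomes R on saturation only through the change in CIP ranking.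

Key step: step 4

Assumption: 3,5-bis(benzyloxy)phenol is taken as a catalogue compound; it is otherwise the known dibenzyl ether of phloroglucinol.

**Route**

Step 1
Reactants: 1 3,5-bis(benzyloxy)phenol
Product: 2 3,5-bis(benzyloxy)-2-bromophenol
Conditions: NBS (1.0 equiv), CH2Cl2, −78 °C to rt
Reagents that add atoms: N-bromosuccinimide, O=C1CCC(=O)N1Br
Why: Electrophilic aromatic bromination with NBS at low temperature in a non-coordinating solvent should go ortho to the free hydroxyl (C2, also para to the C5 ether), because the hydrogen-bonded phenol delivers the reagent there and the alternative C4 site is squeezed between two benzyloxy groups.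

Step 2
Reactants: 2 3,5-bis(benzyloxy)-2-bromophenol
Product: 3 [3,5-bis(benzyloxy)-2-bromophenoxy]trimethylsilane
Conditions: HMDS, THF, 70 °C; evaporate, use crude
Reagents that add atoms: hexamethyldisilazane, C[Si](C)(C)N[Si](C)(C)C
Why: O-Silylation of the phenol with hexamethyldisilazane gives the aryl trimethylsilyl ether with ammonia as the only by-product, so the crude ether can be carried on after evaporation.

Step 3
Reactants: 3 [3,5-bis(benzyloxy)-2-bromophenoxy]trimethylsilane
Product: 6 3,5-bis(benzyloxy)-2-(trimethylsilyl)phenyl trifluoromethanesulfonate, via aryllithium 4 (not isolated), via lithium silylphenoxide 5 (not isolated)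
Conditions: n-BuLi, THF, −100 °C; then Tf2O, −100 °C to rt
Reagents that add atoms: trifluoromethanesulfonic anhydride, O=S(=O)(OS(=O)(=O)C(F)(F)F)C(F)(F)F
Why: Bromine–lithium exchange gives aryllithium 4, which undergoes a retro-Brook 1,3 O-to-C silyl shift to phenoxide 5 that is triflated on oxygen, the standard entry to ortho-silyl aryl triflates.

Step 4
Reactants: 6 3,5-bis(benzyloxy)-2-(trimethylsilyl)phenyl trifluoromethanesulfonate; 7 dibenzyl malonate
Product: 10 benzyl 2,4-bis(benzyloxy)-6-[2-(benzyloxy)-2-oxoethyl]benzoate, via aryne 8 (not isolated), via benzocyclobutene alkoxide 9 (not isolated)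
Conditions: KF (3 equiv), 18-crown-6 (3 equiv), THF, 0 °C to rt
Reagents that add atoms: none
Why: Fluoride attacks silicon of 6 and expels triflate to give 3,5-bis(benzyloxy)benzyne 8; the potassium enolate of 7 adds to the aryne carbon remote from the neighbouring benzyloxy group (forming C6–C1'), which places the aryl anion on the carbon flanked by that oxygen. The aryl anion then closes onto one ester carbonyl to give the four-membered alkoxide 9, and retro-aldol-type fragmentation of 9 breaks the old malonate C–C bond, leaving the benzoate carbon on the ring (C1–C=O) and a benzylic ester enolate that is protonated. The closest known reaction type is the aryne σ-insertion (acyl-alkylation) into malonates and β-ketoesters. The only ring closed is the transient cyclobutene ring, formed by 4-exo-trig attack and reopened in the same operation, so no ring and no stereocentre remain in 10. The selectivity needed is regiochemical: the inductively withdrawing oxygen next to the triple bond, and the distortion it causes in the aryne, steer the nucleophile to the distal carbon, so the carboxyl ends up ortho to oxygen as in the target.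

Step 5
Reactants: 10 benzyl 2,4-bis(benzyloxy)-6-[2-(benzyloxy)-2-oxoethyl]benzoate
Product: 11 benzyl 2,4-bis(benzyloxy)-6-{2-[methoxy(methyl)amino]-2-oxoethyl}benzoate
Conditions: MeNH(OMe)·HCl, AlMe3, CH2Cl2, 0 °C to rt; dilute aq. HCl work-up
Reagents that add atoms: N,O-dimethylhydroxylamine hydrochloride, CNOC.Cl
Why: Weinreb aminolysis with the aluminium amide formed from AlMe3 and the amine salt should occur only at the unhindered arylacetic ester, since the benzoate carbonyl is shielded by two ortho substituents, and the non-basic aluminium amide does not enolise the acidic benzylic CH2.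

Step 6
Reactants: 12 undec-10-yn-1-ol
Product: 13 11-(benzyloxy)undec-1-yne
Conditions: NaH, BnBr, Bu4NI (cat.), THF/DMF, 0 °C to rt
Reagents that add atoms: benzyl bromide, BrCc1ccccc1
Why: Williamson etherification of the primary alkoxide with benzyl bromide, NaH deprotonating the alcohol far faster than the terminal alkyne under these conditions.

Step 7
Reactants: 11 benzyl 2,4-bis(benzyloxy)-6-{2-[methoxy(methyl)amino]-2-oxoethyl}benzoate; 13 11-(benzyloxy)undec-1-yne
Product: 16 benzyl 2,4-bis(benzyloxy)-6-[13-(benzyloxy)-2-oxotridec-3-yn-1-yl]benzoate, via lithium acetylide 14 (not isolated), via tetrahedral lithium adduct 15 (not isolated)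
Conditions: 13, n-BuLi, THF, −78 °C; then 11, −78 to −40 °C; sat. aq. NH4Cl at −40 °C
Reagents that add atoms: none
Why: Weinreb ketone synthesis in which lithium acetylide 14 adds once to the amide and the chelated adduct 15 survives until the quench, so no tertiary alcohol forms, while the weakly basic acetylide should spare the benzylic CH2 and the shielded benzoate.

Step 8
Reactants: 16 benzyl 2,4-bis(benzyloxy)-6-[13-(benzyloxy)-2-oxotridec-3-yn-1-yl]benzoate
Product: 17 benzyl 2,4-bis(benzyloxy)-6-[(2S)-13-(benzyloxy)-2-hydroxytridec-3-yn-1-yl]benzoate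
Conditions: Ru[(S,S)-TsNCHPhCHPhNH](p-cymene) (2 mol %), i-PrOH, rt
Reagents that add atoms: none
Why: Noyori asymmetric transfer hydrogenation of an α,β-acetylenic ketone, in whose bifunctional outer-sphere transition state the alkynyl group takes the place an aryl group has with acetophenone, so the (S,S)-ligand should deliver hydride to the face that gives the (S)-propargylic alcohol, and the neutral medium leaves the triple bond, the esters and the acidic CH2 alone.

Step 9
Reactants: 17 benzyl 2,4-bis(benzyloxy)-6-[(2S)-13-(benzyloxy)-2-hydroxytridec-3-yn-1-yl]benzoate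
Product: 18 benzyl 6-[(2S)-2-(acetyloxy)-13-(benzyloxy)tridec-3-yn-1-yl]-2,4-bis(benzyloxy)benzoate
Conditions: Ac2O, pyridine, DMAP (cat.), CH2Cl2, 0 °C, directly on freshly isolated 17
Reagents that add atoms: acetic anhydride, CC(=O)OC(C)=O
Why: DMAP-catalysed O-acetylation of the secondary alcohol proceeds with retention (the C–O bond is not touched) and should be much faster than attack of the neutral hydroxyl on the doubly ortho-substituted benzoate, so lactonisation to the dihydroisocoumarin is not expected.

Step 10
Reactants: 18 benzyl 6-[(2S)-2-(acetyloxy)-13-(benzyloxy)tridec-3-yn-1-yl]-2,4-bis(benzyloxy)benzoate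
Product: 19 6-[(2R)-2-(acetyloxy)-13-hydroxytridecyl]-2,4-dihydroxybenzoic acid
Conditions: H2 (1 atm), 10% Pd/C, EtOAc, rt
Reagents that add atoms: none
Why: Heterogeneous catalytic hydrogenation over Pd/C saturates the triple bond and hydrogenolyses the two aryl benzyl ethers, the alkyl benzyl ether and the benzyl ester in one operation while the acetate and the stereocentre are untouched, the descriptor changing from S to R only because the saturated chain now ranks below the benzylic carbon.

**Compound list**

1 | 3,5-bis(benzyloxy)phenol | Oc1cc(OCc2ccccc2)cc(OCc2ccccc2)c1 | starting material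
2 | 3,5-bis(benzyloxy)-2-bromophenol | Oc1cc(OCc2ccccc2)cc(OCc2ccccc2)c1Br | intermediate
3 | [3,5-bis(benzyloxy)-2-bromophenoxy]trimethylsilane | C[Si](C)(C)Oc1cc(OCc2ccccc2)cc(OCc2ccccc2)c1Br | intermediate
4 | {2,4-bis(benzyloxy)-6-[(trimethylsilyl)oxy]phenyl}lithium | C[Si](C)(C)Oc1cc(OCc2ccccc2)cc(OCc2ccccc2)c1[Li] | intermediate
5 | lithium 3,5-bis(benzyloxy)-2-(trimethylsilyl)phenoxide | [Li+].[O-]c1cc(OCc2ccccc2)cc(OCc2ccccc2)c1[Si](C)(C)C | intermediate
6 | 3,5-bis(benzyloxy)-2-(trimethylsilyl)phenyl trifluoromethanesulfonate | C[Si](C)(C)c1c(OCc2ccccc2)cc(OCc2ccccc2)cc1OS(=O)(=O)C(F)(F)F | intermediate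
7 | dibenzyl malonate | O=C(CC(=O)OCc1ccccc1)OCc1ccccc1 | starting material
8 | 3,5-bis(benzyloxy)benzyne (1,2-didehydro-3,5-bis(benzyloxy)benzene) | C1#CC(OCc2ccccc2)=CC(OCc2ccccc2)=C1 | intermediate
9 | potassium 2,4,8-tris(benzyloxy)-7-[(benzyloxy)carbonyl]bicyclo[4.2.0]octa-1,3,5-trien-8-olate | [K+].[O-]C1(OCc2ccccc2)C(C(=O)OCc2ccccc2)c2cc(OCc3ccccc3)cc(OCc3ccccc3)c21 | intermediate
10 | benzyl 2,4-bis(benzyloxy)-6-[2-(benzyloxy)-2-oxoethyl]benzoate | O=C(Cc1cc(OCc2ccccc2)cc(OCc2ccccc2)c1C(=O)OCc1ccccc1)OCc1ccccc1 | intermediate
11 | benzyl 2,4-bis(benzyloxy)-6-{2-[methoxy(methyl)amino]-2-oxoethyl}benzoate | CON(C)C(=O)Cc1cc(OCc2ccccc2)cc(OCc2ccccc2)c1C(=O)OCc1ccccc1 | intermediate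
12 | undec-10-yn-1-ol | C#CCCCCCCCCCO | starting material
13 | 11-(benzyloxy)undec-1-yne | C#CCCCCCCCCCOCc1ccccc1 | intermediate
14 | [11-(benzyloxy)undec-1-yn-1-yl]lithium | [Li]C#CCCCCCCCCCOCc1ccccc1 | intermediate
15 | lithium 1-{3,5-bis(benzyloxy)-2-[(benzyloxy)carbonyl]phenyl}-13-(benzyloxy)-2-[methoxy(methyl)amino]tridec-3-yn-2-olate | [Li+].[O-]C(Cc1cc(OCc2ccccc2)cc(OCc2ccccc2)c1C(=O)OCc1ccccc1)(C#CCCCCCCCCCOCc1ccccc1)N(C)OC | intermediate
16 | benzyl 2,4-bis(benzyloxy)-6-[13-(benzyloxy)-2-oxotridec-3-yn-1-yl]benzoate | O=C(Cc1cc(OCc2ccccc2)cc(OCc2ccccc2)c1C(=O)OCc1ccccc1)C#CCCCCCCCCCOCc1ccccc1 | intermediate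
17 | benzyl 2,4-bis(benzyloxy)-6-[(2S)-13-(benzyloxy)-2-hydroxytridec-3-yn-1-yl]benzoate | O[C@H](C#CCCCCCCCCCOCc1ccccc1)Cc1cc(OCc2ccccc2)cc(OCc2ccccc2)c1C(=O)OCc1ccccc1 | intermediate
18 | benzyl 6-[(2S)-2-(acetyloxy)-13-(benzyloxy)tridec-3-yn-1-yl]-2,4-bis(benzyloxy)benzoate | CC(=O)O[C@H](C#CCCCCCCCCCOCc1ccccc1)Cc1cc(OCc2ccccc2)cc(OCc2ccccc2)c1C(=O)OCc1ccccc1 | intermediate
19 | 6-[(2R)-2-(acetyloxy)-13-hydroxytridecyl]-2,4-dihydroxybenzoic acid | CC(=O)O[C@H](CCCCCCCCCCCO)Cc1cc(O)cc(O)c1C(=O)O | target

**Summary**

Total step count: 10. Longest linear sequence: 9 steps (steps 1–5 and 7–10); step 6 prepares the alkyne side fragment.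

**Steps most likely to fail**

Step 4. The ortho-alkoxy aryl anion may be protonated by the malonate before it closes onto the ester, which stops the sequence at simple C-arylation, and the product may be arylated a second time. The fallback leaves aryne chemistry and forms the two ring–carbon bonds one after the other; it sets out from bromophenol 2 and rejoins the route at homophthalate 10. Acylation of 2 with benzyl chloroformate (pyridine, CH2Cl2, 0 °C) should give benzyl 3,5-bis(benzyloxy)-2-bromophenyl carbonate F1. Bromine–lithium exchange (n-BuLi, THF, −100 °C) then triggers an anionic Fries-type 1,3 O-to-C shift of the benzyloxycarbonyl group, the carbon counterpart of the silyl shift in step 3, and a proton quench gives benzyl 2,4-bis(benzyloxy)-6-hydroxybenzoate F2. Triflation (Tf2O, pyridine, CH2Cl2) gives benzyl 2,4-bis(benzyloxy)-6-[(trifluoromethanesulfonyl)oxy]benzoate F3. Palladium-catalysed α-arylation of the zinc ester enolate [2-(benzyloxy)-2-oxoethyl]zinc bromide F4 (from benzyl bromoacetate and Zn dust) with F3 (Pd(dba)2, XPhos, THF, 60 °C) then gives 10.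

Step 7. The acetylide may deprotonate the doubly activated benzylic CH2 of the amide instead of adding, after which the enolate either returns starting material or closes through oxygen onto the benzoate; base-promoted isomerisation of the ynone is a second hazard. The fallback replaces the basic organolithium by a zinc acetylide and an acyl chloride; it sets out from diester 10 and rejoins the route at ynone 16. Selective saponification of the arylacetic ester (LiOH, THF/H2O, 0 °C; the doubly ortho-substituted benzoate resists) should give {3,5-bis(benzyloxy)-2-[(benzyloxy)carbonyl]phenyl}acetic acid F5. Oxalyl chloride with catalytic DMF (CH2Cl2, 0 °C) gives benzyl 2,4-bis(benzyloxy)-6-(2-chloro-2-oxoethyl)benzoate F6, to be used at once. Negishi acylation with [11-(benzyloxy)undec-1-yn-1-yl]zinc chloride F7 (from 14 and ZnCl2) under Pd(PPh3)4 catalysis in THF at rt gives 16.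

Step 10. On palladium the propargylic C–O bond, or the allylic C–O bond once the alkyne is half-reduced, may be hydrogenolysed in competition with saturation, which would delete the acetoxy group and with it the stereocentre. The fallback separates saturation from debenzylation and removes the activation before palladium is used; it sets out from acetate 18 and rejoins the route at target 19. Metal-free reduction of the triple bond with diimide (p-toluenesulfonyl hydrazide, NaOAc, DME/H2O, reflux, excess reagent) should give benzyl 6-[(2R)-2-(acetyloxy)-13-(benzyloxy)tridecyl]-2,4-bis(benzyloxy)benzoate F8, in which the acetate is an ordinary secondary alkyl ester. Hydrogenolysis of the four benzyl groups (H2, 10% Pd/C, EtOAc, rt) then gives 19.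

Further compounds
F1 | step 4 | benzyl 3,5-bis(benzyloxy)-2-bromophenyl carbonate | O=C(OCc1ccccc1)Oc1cc(OCc2ccccc2)cc(OCc2ccccc2)c1Br
F2 | step 4 | benzyl 2,4-bis(benzyloxy)-6-hydroxybenzoate | O=C(OCc1ccccc1)c1c(O)cc(OCc2ccccc2)cc1OCc1ccccc1
F3 | step 4 | benzyl 2,4-bis(benzyloxy)-6-[(trifluoromethanesulfonyl)oxy]benzoate | O=C(OCc1ccccc1)c1c(OS(=O)(=O)C(F)(F)F)cc(OCc2ccccc2)cc1OCc1ccccc1
F4 | step 4 | [2-(benzyloxy)-2-oxoethyl]zinc bromide | Br[Zn]CC(=O)OCc1ccccc1
F5 | step 7 | {3,5-bis(benzyloxy)-2-[(benzyloxy)carbonyl]phenyl}acetic acid | OC(=O)Cc1cc(OCc2ccccc2)cc(OCc2ccccc2)c1C(=O)OCc1ccccc1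
F6 | step 7 | benzyl 2,4-bis(benzyloxy)-6-(2-chloro-2-oxoethyl)benzoate | ClC(=O)Cc1cc(OCc2ccccc2)cc(OCc2ccccc2)c1C(=O)OCc1ccccc1
F7 | step 7 | [11-(benzyloxy)undec-1-yn-1-yl]zinc chloride | Cl[Zn]C#CCCCCCCCCCOCc1ccccc1
F8 | step 10 | benzyl 6-[(2R)-2-(acetyloxy)-13-(benzyloxy)tridecyl]-2,4-bis(benzyloxy)benzoate | CC(=O)O[C@H](CCCCCCCCCCCOCc1ccccc1)Cc1cc(OCc2ccccc2)cc(OCc2ccccc2)c1C(=O)OCc1ccccc1
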